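The data come from a simulation from invented constants, and the scatter is random.

What part of X is gone at 25 h in the flask, what Z stands then, and what should be watched on the way?

| flask | X | D | Q | E | remark | time |
|---|---|---|---|---|---|---|
| dawn | 0.070 M | 1.5 equiv | 1 equiv | 1 equiv | run made earlier |  |
| autumn | 0.28 M | 1.5 equiv | 1 equiv | 1 equiv | run made earlier |  |
| flask | 0.14 M | 1.50 equiv | 1.00 equiv | 1.00 equiv |  | 25 h |

- dawn (time / h: X / %, Z / %): 2.00: 71, 29; 5.00: 62, 39; 10.0: 61, 40; 15.0: 59, 38; 20.0: 58, 42
- autumn (time / h: X / %, Z / %): 4.00: 59, 39; 8.00: 61, 38; 12.0: 61, 41; 15.0: 59, 41; 20.0: 60, 42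

(readings scatter by 1.5 percentage points)

- part of the X gone at 25 h
- the Z standing at 25 h, as a percentage of the X charged

1. In the dawn run the last readings, 58% X and 42% Z, sum to the X charged, so X appears to pass cleanly into Z. Both runs stop with X still present.

2. Suppose D is the limiting reagent, shared among X, Q and E. From 10.0 h onward, the mean Z divided by the D charged gives 0.267 for the dawn run and 0.276 for the autumn run. Their mean, s = 0.271, is the D share: equivalents of Z formed per equivalent of D charged.

3. Test of the one number: the autumn run holds 4.00 times the concentration of the dawn run, yet their plateaus of Z differ by 1.3 percentage points, beside a scatter of 1.5 points. Q and E stayed at the same equivalents, so s is read for those charges.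

4. The flask has the same equivalents, so this reckoning gives s times 1.50 equiv, or 40.7% Z and as much X gone. The dawn run had reached 39% Z at 5.00 h, earlier than 25 h, so the flat stretch of Z is the thing to watch.

5. The forecast gives 40% gone and 40% Z, slightly lower than this reckoning. Of the stall in the two runs it says: “the likely cause is exhaustion of D”.

The flask gives 40.0% of X gone and 40.0% Z at 25 h.

    X + D → Z (k = 0.0480 M⁻¹ min⁻¹)
    Q + D → L (k = 0.0630 M⁻¹ min⁻¹)
    E + D → J (k = 0.0890 M⁻¹ min⁻¹)

At 25.0 h this flask holds 0% of its charged D, less than the 60% of its X left. A neighbouring flask, the same but with 0.600 equiv of D, is reckoned by s at 16.3% Z. That neighbour holds 14.9% Z at 25.0 h.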